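A direct plan would start from a ready-made polymethoxybenzene, acylate it to the 2-hydroxyacetophenone A1, hydroxylate A1 to the hydroquinone A2, condense the benzylated ketone with O-benzylisovanillin to the chalcone A3, close ring C last by oxidative oxa-Michael cyclization, and finish from the flavone A4 by cleaving its 5-methyl ether. Its weakest steps would be:
- the persulfate para-hydroxylation A1 → A2, an arene C–H oxidation that would stop at low conversion and lose material to tar;
- the final Lewis-acid removal of one methyl group out of four from A4, where a second demethylation or acid-induced ring-C isomerization would cost the most precious material;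
- the run-up to A1, in which O-methylation, Friedel–Crafts acylation and ortho-demethylation would put methyl groups on and take them off, spending three steps on one C–C bond.

**Plan of the new route**
Retrosynthesis: after removal of two acid-labile groups, ring A is cut at C5–C6 and re-closed between C6 and C8a to the spiro-cyclobutenone 9. Compound 9 is then cut at C4a–C5 (a formyl carbon), O1–C2 and C4a–C8a into dimethyl squarate and an aryl ynone.
Enabling feature: in ring A the run C6(OH)–C7(OMe)–C8(OMe)–C8a(–O1) is dimethyl squarate itself, two vicinal methyl ethers flanked by two carbonyl oxygens. The C8a oxygen is the ring-C oxygen, so one squarate carbonyl can be tied into ring C as a spiro ether before it becomes C8a.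
Ring order: ring B is bought, ring C is made next (as a spiro dihydropyranone), ring A last; rings A and C aromatize in the same thermal event.
Consequence: no arene C–H is oxidized, no methyl ether is ever cleaved (methyl sits only where the target keeps it), and no acylated ring-A precursor with its methyl shuffling exists.

Key step: step 7

Remark: compounds 6–9 are racemic (one carbinol or spiro centre, which vanishes in step 7). Compound 8 is taken as its chelated hydroxymethylene tautomer, and 9 may form as an E/Z mixture, which has no consequence because C5 ends up aromatic.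

**Step 1**
Reactants: 1 isovanillin (3-hydroxy-4-methoxybenzaldehyde)
Product: 2 4-methoxy-3-(methoxymethoxy)benzaldehyde
Conditions: MOMCl (1.3 equiv), iPr2NEt (1.6 equiv), CH2Cl2, 0 °C to rt
Reagents that add atoms: chloromethyl methyl ether, COCCl
Why: Base-mediated O-alkylation of the phenol with the α-chloro ether (Williamson-type acetal formation) should give the MOM ether, which tolerates every basic, thermal and π-acidic step that follows and leaves in the final acid step.

**Step 2**
Reactants: 2 4-methoxy-3-(methoxymethoxy)benzaldehyde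
Product: 3 4-ethynyl-1-methoxy-2-(methoxymethoxy)benzene
Conditions: dimethyl (1-diazo-2-oxopropyl)phosphonate (1.2 equiv), K2CO3 (2 equiv), MeOH, rt
Reagents that add atoms: dimethyl (1-diazo-2-oxopropyl)phosphonate, CC(=O)C(=[N+]=[N-])P(=O)(OC)OC
Why: Seyferth–Gilbert homologation in its Ohira–Bestmann form should convert the non-enolizable aryl aldehyde into the terminal alkyne by olefination to a diazoalkene, loss of N2 and 1,2-hydride shift.

**Step 3**
Reactants: 3 4-ethynyl-1-methoxy-2-(methoxymethoxy)benzene
Product: 4 4-[4-methoxy-3-(methoxymethoxy)phenyl]but-3-yn-2-one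
Conditions: n-BuLi (1.05 equiv), THF, −78 °C; N-methoxy-N-methylacetamide (1.2 equiv), −78 to 0 °C; aq NH4Cl
Reagents that add atoms: N-methoxy-N-methylacetamide, CC(=O)N(C)OC
Why: Weinreb ketone synthesis: the lithium acetylide should add once to the amide, because the chelated tetrahedral adduct survives until work-up and so prevents over-addition.

**Step 4**
Reactants: 4 4-[4-methoxy-3-(methoxymethoxy)phenyl]but-3-yn-2-one; 5 dimethyl squarate (3,4-dimethoxycyclobut-3-ene-1,2-dione)
Product: 6 racemic 4-hydroxy-2,3-dimethoxy-4-{4-[4-methoxy-3-(methoxymethoxy)phenyl]-2-oxobut-3-yn-1-yl}cyclobut-2-en-1-one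
Conditions: LiN(iPr)2 (1.05 equiv), THF, −78 °C; 5 (1.1 equiv), −78 °C; AcOH quench at −78 °C
Reagents that add atoms: none
Why: Directed aldol addition: the kinetic lithium enolate of the methyl ketone should add 1,2 to one of the two equivalent, strain-activated carbonyl groups of 5, as hard lithium nucleophiles do with squarate esters at −78 °C, and protonation before warming forestalls retro-aldol cleavage; the new carbinol centre forms as a racemate and is destroyed in step 7.

**Step 5**
Reactants: 6 racemic 4-hydroxy-2,3-dimethoxy-4-{4-[4-methoxy-3-(methoxymethoxy)phenyl]-2-oxobut-3-yn-1-yl}cyclobut-2-en-1-one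
Product: 7 racemic 2,3-dimethoxy-6-[4-methoxy-3-(methoxymethoxy)phenyl]-5-oxaspiro[3.5]nona-2,6-diene-1,8-dione
Conditions: Ph3PAuNTf2 (3 mol%), CH2Cl2, rt
Reagents that add atoms: none
Why: 6-endo-dig hydroalkoxylation (intramolecular oxa-Michael addition) of a β-hydroxy ynone under π-acid catalysis is a standard entry to 2,3-dihydro-4H-pyran-4-ones: the tertiary hydroxyl should add to the aryl-bearing alkyne carbon (the conjugate position; 5-exo attack would be anti-Michael), which fixes the former squarate oxygen as O1 before ring A exists.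

**Step 6**
Reactants: 7 racemic 2,3-dimethoxy-6-[4-methoxy-3-(methoxymethoxy)phenyl]-5-oxaspiro[3.5]nona-2,6-diene-1,8-dione
Product: 9 racemic 9-{[tert-butyl(dimethyl)silyl]oxymethylidene}-2,3-dimethoxy-6-[4-methoxy-3-(methoxymethoxy)phenyl]-5-oxaspiro[3.5]nona-2,6-diene-1,8-dione, via hydroxymethylene ketone 8 (not isolated)
Conditions: LiN(iPr)2 (1.1 equiv), THF, −78 °C; HCO2CH2CF3 (1.5 equiv), −78 °C; AcOH, −78 °C, extractive work-up; crude 8, TBSCl (1.2 equiv), imidazole (2 equiv), CH2Cl2, 0 °C
Reagents that add atoms: 2,2,2-trifluoroethyl formate, O=COCC(F)(F)F; tert-butyldimethylsilyl chloride, CC(C)(C)[Si](C)(C)Cl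
Why: Crossed Claisen formylation of the only enolizable carbon (C9, the future C4a) with the highly electrophilic trifluoroethyl formate at −78 °C, where β-elimination of the ring oxygen is held back because it would create a strained alkylidenecyclobutenone, followed by imidazole-promoted O-silylation of the chelated enol 8, should supply C5 with its oxygen and a group that falls off in the last step.

**Step 7**
Reactants: 9 racemic 9-{[tert-butyl(dimethyl)silyl]oxymethylidene}-2,3-dimethoxy-6-[4-methoxy-3-(methoxymethoxy)phenyl]-5-oxaspiro[3.5]nona-2,6-diene-1,8-dione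
Product: 12 5-(tert-butyldimethylsilyloxy)-6-hydroxy-7,8-dimethoxy-2-[4-methoxy-3-(methoxymethoxy)phenyl]-4H-chromen-4-one, via dienylketene 10 (not isolated), via cyclohexadienone 11 (not isolated)
Conditions: degassed toluene (0.01 M), 110 °C, 2 h, Ar
Reagents that add atoms: none
Why: Heating should open the cyclobutenone by thermal conrotatory 4π-electrocyclic cleavage of the C6–C8a bond to the dienylketene 10, in which the ketene carbon C6 and the silyloxymethylene carbon C5 are the termini of a hexatriene held s-cis by ring C; 6π-electrocyclization then forms the C5–C6 bond, closing ring A as a six-membered carbocycle, and enolization of the cyclohexadienone 11 gives the phenol while ring C becomes the aromatic 4-pyranone in the same event. The closest known reaction type is the Moore rearrangement of 4-alkenyl-4-alkoxycyclobutenones to hydroquinone monoethers. The selectivity needed is torquoselectivity: the oxygen at the breaking carbon (O1) must rotate outward so that C4a turns toward the ketene, which is the established preference of oxygen donors, and because the ring opening is reversible and O1 is an ether with no O–H to lactonize onto the ketene, the unproductive rotamer can only revert. Regiochemistry needs no control, since the two methyl ethers of 5 are by construction 7-OMe and 8-OMe, the squarate carbonyl oxygens are O1 and 6-OH, and C5 brings its own oxygen. No stereocentre remains, because the spiro centre of 9 and the transient C5 centre of 11 are both lost on aromatization. High dilution and exclusion of air protect the ketene from dimerization and the electron-rich phenol from oxidation.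

**Step 8**
Reactants: 12 5-(tert-butyldimethylsilyloxy)-6-hydroxy-7,8-dimethoxy-2-[4-methoxy-3-(methoxymethoxy)phenyl]-4H-chromen-4-one
Product: 13 5,6-dihydroxy-2-(3-hydroxy-4-methoxyphenyl)-7,8-dimethoxy-4H-chromen-4-one (5,6,3'-trihydroxy-7,8,4'-trimethoxyflavone)
Conditions: 3 M HCl, MeOH–THF, 50 °C, N2
Reagents that add atoms: none
Why: Acid-catalysed acetal exchange should remove the MOM ether and acid methanolysis the aryl silyl ether in one non-selective global deprotection, while the three methyl ethers are inert to dilute HCl and no choice among ether groups has to be made.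

**Compound list**
1 | isovanillin (3-hydroxy-4-methoxybenzaldehyde) | COc1ccc(C=O)cc1O | starting material
2 | 4-methoxy-3-(methoxymethoxy)benzaldehyde | COc1ccc(C=O)cc1OCOC | intermediate
3 | 4-ethynyl-1-methoxy-2-(methoxymethoxy)benzene | C#Cc1ccc(OC)c(OCOC)c1 | intermediate
4 | 4-[4-methoxy-3-(methoxymethoxy)phenyl]but-3-yn-2-one | CC(=O)C#Cc1ccc(OC)c(OCOC)c1 | intermediate
5 | dimethyl squarate (3,4-dimethoxycyclobut-3-ene-1,2-dione) | COC1=C(OC)C(=O)C1=O | starting material
6 | racemic 4-hydroxy-2,3-dimethoxy-4-{4-[4-methoxy-3-(methoxymethoxy)phenyl]-2-oxobut-3-yn-1-yl}cyclobut-2-en-1-one | COC1=C(OC)C(O)(CC(=O)C#Cc2ccc(OC)c(OCOC)c2)C1=O | intermediate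
7 | racemic 2,3-dimethoxy-6-[4-methoxy-3-(methoxymethoxy)phenyl]-5-oxaspiro[3.5]nona-2,6-diene-1,8-dione | COC1=C(OC)C2(CC(=O)C=C(c3ccc(OC)c(OCOC)c3)O2)C1=O | intermediate
8 | racemic (Z)-9-(hydroxymethylidene)-2,3-dimethoxy-6-[4-methoxy-3-(methoxymethoxy)phenyl]-5-oxaspiro[3.5]nona-2,6-diene-1,8-dione (chelated enol of the 9-formyl ketone) | O/C=C1\C(=O)C=C(c2ccc(OC)c(OCOC)c2)OC13C(OC)=C(OC)C3=O | intermediate
9 | racemic 9-{[tert-butyl(dimethyl)silyl]oxymethylidene}-2,3-dimethoxy-6-[4-methoxy-3-(methoxymethoxy)phenyl]-5-oxaspiro[3.5]nona-2,6-diene-1,8-dione (E/Z not defined) | CC(C)(C)[Si](C)(C)OC=C1C(=O)C=C(c2ccc(OC)c(OCOC)c2)OC13C(OC)=C(OC)C3=O | intermediate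
10 | 3-[(tert-butyldimethylsilyloxy)methylidene]-2-(1,2-dimethoxy-3-oxoprop-2-en-1-ylidene)-6-[4-methoxy-3-(methoxymethoxy)phenyl]-2,3-dihydro-4H-pyran-4-one (dienylketene, ketene arm cis to C3 of the pyranone) | O=C=C(OC)/C(OC)=C1/OC(c2ccc(OC)c(OCOC)c2)=CC(=O)C1=CO[Si](C)(C)C(C)(C)C | intermediate
11 | racemic 5-(tert-butyldimethylsilyloxy)-7,8-dimethoxy-2-[4-methoxy-3-(methoxymethoxy)phenyl]-5H-chromene-4,6-dione | COC1=C(OC)C2=C(C(=O)C=C(c3ccc(OC)c(OCOC)c3)O2)C(O[Si](C)(C)C(C)(C)C)C1=O | intermediate
12 | 5-(tert-butyldimethylsilyloxy)-6-hydroxy-7,8-dimethoxy-2-[4-methoxy-3-(methoxymethoxy)phenyl]-4H-chromen-4-one | COc1ccc(-c2cc(=O)c3c(O[Si](C)(C)C(C)(C)C)c(O)c(OC)c(OC)c3o2)cc1OCOC | intermediate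
13 | 5,6-dihydroxy-2-(3-hydroxy-4-methoxyphenyl)-7,8-dimethoxy-4H-chromen-4-one (achiral) | COc1ccc(-c2cc(=O)c3c(O)c(O)c(OC)c(OC)c3o2)cc1O | target

**Step count and risks**
Total steps: 8. Longest linear sequence: 8 (1 → 13); dimethyl squarate 5 enters at step 4.

Steps most likely to fail:

1. Step 6. The C9 enolate may expel the ring-C oxygen (retro-oxa-Michael opening of ring C) before or after it is formylated. Fallback, from 7 back to 8: soft enolization with TMSOTf and Et3N in CH2Cl2 at 0 °C, which avoids a free enolate, would give the silyl dienol ether 2,3-dimethoxy-6-[4-methoxy-3-(methoxymethoxy)phenyl]-8-(trimethylsilyloxy)-5-oxaspiro[3.5]nona-2,6,8-trien-1-one F1. Electrophilic formylation of F1 with (chloromethylidene)dimethyliminium chloride (Vilsmeier salt) in CH2Cl2 at 0 °C would give the enaminone 9-[(dimethylamino)methylidene]-2,3-dimethoxy-6-[4-methoxy-3-(methoxymethoxy)phenyl]-5-oxaspiro[3.5]nona-2,6-diene-1,8-dione F2. Hydrolysis of F2 with cold dilute aqueous HCl in THF would deliver the hydroxymethylene ketone 8, which is silylated as in step 6.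

2. Step 4. The aldol addition may revert on warming or work-up, or the enolate may add in conjugate fashion at a methoxy-bearing ring carbon with loss of methoxide. Fallback, from 4 back to 7 (bypassing 6): hydration of the ynone (Ph3PAuNTf2 cat., wet dioxane, 60 °C) would give 1-[4-methoxy-3-(methoxymethoxy)phenyl]butane-1,3-dione F3. Its dianion (LiN(iPr)2, 2.2 equiv, THF, −78 to 0 °C), whose terminal carbanion adds essentially irreversibly, would be added to 5 at −78 °C to give 4-hydroxy-2,3-dimethoxy-4-{4-[4-methoxy-3-(methoxymethoxy)phenyl]-2,4-dioxobutyl}cyclobut-2-en-1-one F4. Cyclodehydration of F4 (pyridinium p-toluenesulfonate, MgSO4, CH2Cl2, rt) would close ring C and give 7.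

3. Step 5. The tertiary, alkoxy-stabilized C–O bond of the hydroxycyclobutenone may ionize at the Lewis acid (loss of methanol toward a cyclobutenedione), or retro-aldol cleavage may outrun hydroalkoxylation. Fallback, from 6 back to 7: conjugate addition of Et2NH to the ynone (EtOH, rt) would give the vinylogous amide (E)-4-{4-(diethylamino)-4-[4-methoxy-3-(methoxymethoxy)phenyl]-2-oxobut-3-en-1-yl}-4-hydroxy-2,3-dimethoxycyclobut-2-en-1-one F5. Warming F5 with AcOH in toluene should let the tertiary hydroxyl displace diethylamine by addition–elimination at the β-carbon, closing the dihydropyranone 7 without any π-acid.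

**Further compounds**
F1 | step 6 | 2,3-dimethoxy-6-[4-methoxy-3-(methoxymethoxy)phenyl]-8-(trimethylsilyloxy)-5-oxaspiro[3.5]nona-2,6,8-trien-1-one (racemic) | COC1=C(OC)C2(C=C(O[Si](C)(C)C)C=C(c3ccc(OC)c(OCOC)c3)O2)C1=O
F2 | step 6 | 9-[(dimethylamino)methylidene]-2,3-dimethoxy-6-[4-methoxy-3-(methoxymethoxy)phenyl]-5-oxaspiro[3.5]nona-2,6-diene-1,8-dione (racemic, E/Z not defined) | CN(C)C=C1C(=O)C=C(c2ccc(OC)c(OCOC)c2)OC13C(OC)=C(OC)C3=O
F3 | step 4 | 1-[4-methoxy-3-(methoxymethoxy)phenyl]butane-1,3-dione | CC(=O)CC(=O)c1ccc(OC)c(OCOC)c1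
F4 | step 4 | racemic 4-hydroxy-2,3-dimethoxy-4-{4-[4-methoxy-3-(methoxymethoxy)phenyl]-2,4-dioxobutyl}cyclobut-2-en-1-one | COC1=C(OC)C(O)(CC(=O)CC(=O)c2ccc(OC)c(OCOC)c2)C1=O
F5 | step 5 | racemic (E)-4-{4-(diethylamino)-4-[4-methoxy-3-(methoxymethoxy)phenyl]-2-oxobut-3-en-1-yl}-4-hydroxy-2,3-dimethoxycyclobut-2-en-1-one | CCN(CC)/C(=C/C(=O)CC1(O)C(OC)=C(OC)C1=O)c1ccc(OC)c(OCOC)c1
A1 | direct plan | 1-(2-hydroxy-3,4,6-trimethoxyphenyl)ethanone | CC(=O)c1c(O)c(OC)c(OC)cc1OC
A2 | direct plan | 1-(2,5-dihydroxy-3,4,6-trimethoxyphenyl)ethanone | CC(=O)c1c(O)c(OC)c(OC)c(O)c1OC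
A3 | direct plan | (E)-1-(5-benzyloxy-2-hydroxy-3,4,6-trimethoxyphenyl)-3-(3-benzyloxy-4-methoxyphenyl)prop-2-en-1-one | COc1ccc(/C=C/C(=O)c2c(O)c(OC)c(OC)c(OCc3ccccc3)c2OC)cc1OCc1ccccc1
A4 | direct plan | 6-hydroxy-2-(3-hydroxy-4-methoxyphenyl)-5,7,8-trimethoxy-4H-chromen-4-one | COc1ccc(-c2cc(=O)c3c(OC)c(O)c(OC)c(OC)c3o2)cc1O
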